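Ring A (C4a, C5, C6 with its methyl, C7, C8, C8a) is the isoprene [4+2] retron of a ring-fusion dienophile, and ring B (C1–C4, C2 methyl) carries the oxidation pattern of methyl-p-benzoquinone. The route therefore rests on cutting C4a–C5 and C8–C8a. One catalytic enantioselective Diels–Alder reaction closes ring A, forms both bonds, places the C6 methyl and sets C4a, from which every other decalin stereocentre is relayed. The precursor is dearomatised phenol 2, a 2-methylquinone 4,4-dimethyl monoketal whose only unsubstituted enone alkene is the dienophile. The acylpyridone is then assembled by two aryllithium additions and N-hydroxylated last.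

Key step: step 2

Assumption: the senses of induction of the two chiral catalysts ((S)-BINOL–titanium in step 2, (S,S)-TsDPEN–ruthenium in step 10) are assigned by analogy with related substrates; if either is opposite in practice, the antipodal ligand is used and nothing else changes.

Step 1
Reactants: 1 4-methoxy-2-methylphenol
Product: 2 4,4-dimethoxy-2-methylcyclohexa-2,5-dien-1-one
Conditions: PhI(OAc)2, MeOH, 0 °C → rt
Reagents that add atoms: methanol, CO
Why: Hypervalent-iodine oxidative dearomatisation of a para-methoxyphenol in methanol traps the phenoxonium ion at C4 as the dimethyl ketal, the standard entry to quinone monoketals.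

Step 2
Reactants: 2 4,4-dimethoxy-2-methylcyclohexa-2,5-dien-1-one; 3 isoprene
Product: 4 (4aR,8aS)-4,4-dimethoxy-2,6-dimethyl-4a,5,8,8a-tetrahydronaphthalen-1(4H)-one (cis-fused)
Conditions: (S)-BINOL (cat.), TiCl2(OiPr)2 (cat.), 4 Å MS, CH2Cl2, −20 °C → rt, isoprene in excess
Reagents that add atoms: none
Why: A concerted, asynchronous endo [4+2] cycloaddition of isoprene to the Lewis-acid-bound dienone, the known BINOL–titanium-catalysed enantioselective Diels–Alder reaction of 1,4-quinone monoketals. Ring A is closed by intermolecular [4+2] annulation onto C5=C6 of 2, forming C4a–C5 and C8–C8a suprafacially, hence the cis fusion. C4a is set by the catalyst and C8a is tied to it by the suprafacial addition: the C2 methyl should push titanium onto the carbonyl lone pair on the C6 side, and the binaphthyl wall then covers one face of C5=C6. The regiochemistry (methyl at C6, "para" to the carbonyl-bearing C8a) follows from the larger LUMO coefficient at the β-carbon next to the ketal meeting the more nucleophilic CH2 terminus of isoprene next to its methyl-bearing carbon. Site selectivity is secured by the substrate, since the methyl-bearing C2=C3 alkene is the poorer dienophile, and the ketal masks the second carbonyl and blocks aromatisation.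

Step 3
Reactants: 4 cis-fused adduct
Product: 5 (4aR,8aR)-4,4-dimethoxy-2,6-dimethyl-4a,5,8,8a-tetrahydronaphthalen-1(4H)-one (trans-fused)
Conditions: NaOMe (cat.), MeOH, rt
Reagents that add atoms: none
Why: Reversible enolisation of the C1 ketone toward C8a (base-mediated epimerisation, methanol matching the ketal) should funnel the cis adduct to the more stable trans-fused enone, while C4a, which has no acidifying neighbour, keeps the configuration set in step 2.

Step 4
Reactants: 5 trans-fused enone
Product: 6 (4aR,8aR)-4,4-dimethoxy-2,6-dimethyl-1-methylidene-1,4,4a,5,8,8a-hexahydronaphthalene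
Conditions: Ph3PCH3Br, KOtBu, THF, 0 °C → rt
Reagents that add atoms: methyltriphenylphosphonium bromide, C[P+](c1ccccc1)(c1ccccc1)c1ccccc1.[Br-]
Why: Wittig methylenation of the enone carbonyl installs the C1 carbon; the substrate is already the thermodynamic C8a epimer, so the basic ylide cannot erode it, and C8a is no longer enolisable afterwards.

Step 5
Reactants: 6 methylidene ketal
Product: 8 tosylhydrazone of the dienone, via dienone 7 (not isolated)
Conditions: PPTS (cat.), THF/H2O, 0 °C → rt; then TsNHNH2, EtOH, rt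
Reagents that add atoms: 4-methylbenzenesulfonohydrazide, Cc1ccc(cc1)S(=O)(=O)NN
Why: The dienylic dimethyl ketal ionises under very mild acid (ketal hydrolysis) and the ketone condenses at once with the sulfonylhydrazide (hydrazone formation), which keeps the lifetime of the isomerisation-prone dienone short and leaves C4a in its preferred trans arrangement.

Step 6
Reactants: 8 tosylhydrazone
Product: 11 (2R,4aS,8aR)-2,6-dimethyl-1-methylidene-1,2,4a,5,8,8a-hexahydronaphthalene, via N-boryl hydrazine 9 (not isolated), via allylic diazene 10 (not isolated)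
Conditions: catecholborane, CHCl3, 0 °C; then NaOAc·3H2O, 60 °C; crude triene (volatile) used directly
Reagents that add atoms: none
Why: 1,2-Reduction of the enone tosylhydrazone by catecholborane, sulfinate loss and retro-ene fragmentation of the allylic diazene (reductive 1,3-transposition) move the alkene to C3=C4; hydride is expected to add axially to C4 on the α face, so the diazene sits on the β face and passes its hydrogen suprafacially to the β face of C2, leaving the C2 methyl α (2R).

Step 7
Reactants: 11 triene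
Product: 13 [(1R,2R,4aS,8aR)-2,6-dimethyl-1,2,4a,5,8,8a-hexahydronaphthalen-1-yl]methanol, via B-alkyl-9-BBN adduct 12 (not isolated)
Conditions: 9-BBN, THF, 0 °C → rt; then NaOH, H2O2, 0 °C
Reagents that add atoms: hydrogen peroxide, OO
Why: Brown hydroboration–oxidation with 9-BBN is selective for the exocyclic 1,1-disubstituted alkene over both ring alkenes, puts boron on the terminal carbon and delivers hydrogen to C1 from the β face opposite the pseudoaxial C2 methyl, giving the equatorial hydroxymethyl group (1R).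

Step 8
Reactants: 13 unsaturated alcohol
Product: 14 [(1R,2R,4aS,6R,8aR)-2,6-dimethyl-1,2,4a,5,6,7,8,8a-octahydronaphthalen-1-yl]methanol
Conditions: Mn(dpm)3 (cat., dpm = dipivaloylmethanate), PhSiH3, tBuOOH, iPrOH, rt
Reagents that add atoms: none
Why: Mukaiyama-type hydrogen-atom-transfer hydrogenation reduces the trisubstituted C6=C7 alkene through the tertiary C6 radical and leaves the 1,2-disubstituted C3=C4 alkene alone; axial hydrogen capture by the radical should give the equatorial C6 methyl (6R), the thermodynamic epimer.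

Step 9
Reactants: 14 saturated alcohol
Product: 15 (1R,2R,4aS,6R,8aR)-2,6-dimethyl-1,2,4a,5,6,7,8,8a-octahydronaphthalene-1-carbaldehyde
Conditions: Dess–Martin periodinane, NaHCO3, CH2Cl2, 0 °C → rt
Reagents that add atoms: none
Why: Dess–Martin oxidation of the primary alcohol under buffered conditions does not epimerise C1, and the equatorial aldehyde is the stable epimer in any case.

Step 10
Reactants: 16 1,4-dioxaspiro[4.5]dec-6-en-8-one
Product: 17 (8S)-1,4-dioxaspiro[4.5]dec-6-en-8-ol
Conditions: RuCl(p-cymene)[(S,S)-TsDPEN] (cat.), HCO2Na, Bu4NCl, CH2Cl2/H2O, rt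
Reagents that add atoms: none
Why: Noyori-type asymmetric transfer hydrogenation reduces the enone carbonyl 1,2, the alkene acting as the π-substituent that the ligand recognises, so the (S,S)-ligand is expected to give the S carbinol.

Step 11
Reactants: 17 allylic alcohol
Product: 18 tert-butyl{[(8S)-1,4-dioxaspiro[4.5]dec-6-en-8-yl]oxy}dimethylsilane
Conditions: TBSCl, imidazole, DMF, rt
Reagents that add atoms: tert-butyldimethylsilyl chloride, CC(C)(C)[Si](C)(C)Cl
Why: Standard silylation of a secondary alcohol protects the future C4' hydroxyl and supplies the bulky group that directs step 13.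

Step 12
Reactants: 18 silyl ether ketal
Product: 19 (4S)-4-[(tert-butyldimethylsilyl)oxy]cyclohex-2-en-1-one
Conditions: montmorillonite K10, CH2Cl2, rt
Reagents that add atoms: water, O
Why: Mild acid-clay hydrolysis of the allylic dioxolane unmasks the enone without cleaving the silyl ether, and the carbinol carbon becomes C4 of the enone with unchanged configuration.

Step 13
Reactants: 19 silyloxy enone
Product: 20 (1R,5S,6S)-5-[(tert-butyldimethylsilyl)oxy]-7-oxabicyclo[4.1.0]heptan-2-one
Conditions: H2O2 (30% aq.), BnMe3NOH (cat.), THF, 0 °C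
Reagents that add atoms: hydrogen peroxide, OO
Why: Weitz–Scheffer nucleophilic epoxidation, in which hydroperoxide adds to the β-carbon anti to the adjacent silyloxy group, should give the trans epoxy ketone and so set both epoxide carbons.

Step 14
Reactants: 21 5-bromo-2,4-dichloropyridine
Product: 22 5-bromo-2,4-bis[2-(trimethylsilyl)ethoxy]pyridine
Conditions: NaH, Me3SiCH2CH2OH, DMF, 0 → 80 °C
Reagents that add atoms: 2-(trimethylsilyl)ethanol, C[Si](C)(C)CCO
Why: Two-fold SNAr of the 4- and 2-chlorides by the alkoxide (the 5-bromide is inert) gives O-bound, fluoride-cleavable masks for both pyridone oxygens and avoids any N-alkylation.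

Step 15
Reactants: 22 bromopyridine; 20 epoxy ketone
Product: 24 (1R,2R,5S,6S)-2-{4,6-bis[2-(trimethylsilyl)ethoxy]pyridin-3-yl}-5-[(tert-butyldimethylsilyl)oxy]-7-oxabicyclo[4.1.0]heptan-2-ol, via 5-lithiopyridine 23 (not isolated)
Conditions: n-BuLi, THF, −78 °C; then 20, −78 °C; aq. NH4Cl
Reagents that add atoms: none
Why: Bromine–lithium exchange followed by 1,2-addition of the aryllithium to the α,β-epoxy ketone anti to the epoxide oxygen should place the new tertiary hydroxyl cis to the epoxide (2R).

Step 16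
Reactants: 24 pyridyl carbinol; 15 decalin aldehyde
Product: 26 secondary pyridyl carbinol (both epimers at the new carbinol carbon), via dilithio species 25 (not isolated)
Conditions: t-BuLi (2.2 equiv), THF, −78 °C; then 15, −78 → −40 °C; aq. NH4Cl
Reagents that add atoms: none
Why: Directed ortho-lithiation at the one ring position flanked by both alkoxy groups (after deprotonation of the hydroxyl) and addition to the aldehyde joins the two halves, and the new carbinol centre is removed in step 17, so its configuration does not matter.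

Step 17
Reactants: 26 secondary carbinol
Product: 27 aryl ketone
Conditions: Dess–Martin periodinane, NaHCO3, CH2Cl2, rt
Reagents that add atoms: none
Why: Dess–Martin oxidation converts the secondary carbinol into the C3 acyl group while the tertiary alcohol, epoxide, silyl groups and alkene are inert.

Step 18
Reactants: 27 protected ketone
Product: 28 3-[(1R,2R,4aS,6R,8aR)-2,6-dimethyl-1,2,4a,5,6,7,8,8a-octahydronaphthalene-1-carbonyl]-5-[(1R,2R,5S,6R)-2,5-dihydroxy-7-oxabicyclo[4.1.0]heptan-2-yl]-4-hydroxypyridin-2(1H)-one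
Conditions: Bu4NF, AcOH, THF, rt → 40 °C
Reagents that add atoms: none
Why: Fluoride triggers β-elimination of both 2-(trimethylsilyl)ethyl ethers and cleaves the silyl ether (fluoride-mediated desilylation), and acetic acid buffering should keep the medium from becoming basic enough for epoxide migration or intramolecular epoxide opening.

Step 19
Reactants: 28 4-hydroxy-2-pyridone
Product: 31 target compound, via tetrakis(trimethylsilyl) ether 29 (not isolated), via silylated N-oxide 30 (not isolated)
Conditions: BSA, Me3SiCl (cat.), CH2Cl2, 40 °C; then MoO(O2)2(py)(HMPA), CH2Cl2, rt; then aq. Na4EDTA, aq. citric acid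
Reagents that add atoms: oxodiperoxo(pyridine)(hexamethylphosphoric triamide)molybdenum, O=[Mo]12(OO1)OO2.c1ccncc1.CN(C)P(=O)(N(C)C)N(C)C
Why: Transient per-silylation gives the 2-silyloxypyridine, whose nitrogen is oxidised by the peroxomolybdenum complex (the known N-hydroxylation of 2-pyridones through their O-silyl derivatives), the reagent is not expected to epoxidise the unactivated C3=C4 alkene at room temperature, and aqueous work-up strips the trimethylsilyl groups.

Compound list
1 | 4-methoxy-2-methylphenol | COc1ccc(O)c(C)c1 | starting material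
2 | 4,4-dimethoxy-2-methylcyclohexa-2,5-dien-1-one | COC1(OC)C=CC(=O)C(C)=C1 | intermediate
3 | isoprene (2-methylbuta-1,3-diene) | C=CC(C)=C | starting material
4 | (4aR,8aS)-4,4-dimethoxy-2,6-dimethyl-4a,5,8,8a-tetrahydronaphthalen-1(4H)-one, cis-fused | CC1=CC[C@@H]2C(=O)C(C)=CC(OC)(OC)[C@@H]2C1 | intermediate
5 | (4aR,8aR)-4,4-dimethoxy-2,6-dimethyl-4a,5,8,8a-tetrahydronaphthalen-1(4H)-one, trans-fused | CC1=CC[C@H]2C(=O)C(C)=CC(OC)(OC)[C@@H]2C1 | intermediate
6 | (4aR,8aR)-4,4-dimethoxy-2,6-dimethyl-1-methylidene-1,4,4a,5,8,8a-hexahydronaphthalene | CC1=CC[C@H]2C(=C)C(C)=CC(OC)(OC)[C@@H]2C1 | intermediate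
7 | (4aR,8aR)-3,7-dimethyl-4-methylidene-4a,5,8,8a-tetrahydronaphthalen-1(4H)-one | CC1=CC[C@H]2C(=C)C(C)=CC(=O)[C@@H]2C1 | intermediate
8 | N'-[(4aR,8aR)-3,7-dimethyl-4-methylidene-4a,5,8,8a-tetrahydronaphthalen-1(4H)-ylidene]-4-methylbenzenesulfonohydrazide (C=N geometry not controlled) | CC1=CC[C@H]2C(=C)C(C)=CC(=NNS(=O)(=O)c3ccc(C)cc3)[C@@H]2C1 | intermediate
9 | N-(1,3,2-benzodioxaborol-2-yl)-N-[(1S,4aR,8aR)-3,7-dimethyl-4-methylidene-1,4,4a,5,8,8a-hexahydronaphthalen-1-yl]-N'-tosylhydrazine | CC1=CC[C@H]2C(=C)C(C)=C[C@@H](N(NS(=O)(=O)c3ccc(C)cc3)B3Oc4ccccc4O3)[C@@H]2C1 | intermediate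
10 | [(1S,4aR,8aR)-3,7-dimethyl-4-methylidene-1,4,4a,5,8,8a-hexahydronaphthalen-1-yl]diazene | CC1=CC[C@H]2C(=C)C(C)=C[C@@H](N=N)[C@@H]2C1 | intermediate
11 | (2R,4aS,8aR)-2,6-dimethyl-1-methylidene-1,2,4a,5,8,8a-hexahydronaphthalene | CC1=CC[C@H]2C(=C)[C@H](C)C=C[C@@H]2C1 | intermediate
12 | 9-{[2,6-dimethyl-1,2,4a,5,8,8a-hexahydronaphthalen-1-yl]methyl}-9-borabicyclo[3.3.1]nonane, ring stereocentres as in 13 | CC1=CC[C@H]2[C@H](CB3C4CCCC3CCC4)[C@H](C)C=C[C@@H]2C1 | intermediate
13 | [(1R,2R,4aS,8aR)-2,6-dimethyl-1,2,4a,5,8,8a-hexahydronaphthalen-1-yl]methanol | CC1=CC[C@H]2[C@H](CO)[C@H](C)C=C[C@@H]2C1 | intermediate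
14 | [(1R,2R,4aS,6R,8aR)-2,6-dimethyl-1,2,4a,5,6,7,8,8a-octahydronaphthalen-1-yl]methanol | C[C@@H]1CC[C@H]2[C@H](CO)[C@H](C)C=C[C@@H]2C1 | intermediate
15 | (1R,2R,4aS,6R,8aR)-2,6-dimethyl-1,2,4a,5,6,7,8,8a-octahydronaphthalene-1-carbaldehyde | C[C@@H]1CC[C@H]2[C@H](C=O)[C@H](C)C=C[C@@H]2C1 | intermediate
16 | 1,4-dioxaspiro[4.5]dec-6-en-8-one | O=C1C=CC2(OCCO2)CC1 | starting material
17 | (8S)-1,4-dioxaspiro[4.5]dec-6-en-8-ol | O[C@@H]1C=CC2(OCCO2)CC1 | intermediate
18 | tert-butyl{[(8S)-1,4-dioxaspiro[4.5]dec-6-en-8-yl]oxy}dimethylsilane | CC(C)(C)[Si](C)(C)O[C@@H]1C=CC2(OCCO2)CC1 | intermediate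
19 | (4S)-4-[(tert-butyldimethylsilyl)oxy]cyclohex-2-en-1-one | O=C1CC[C@H](O[Si](C)(C)C(C)(C)C)C=C1 | intermediate
20 | (1R,5S,6S)-5-[(tert-butyldimethylsilyl)oxy]-7-oxabicyclo[4.1.0]heptan-2-one (epoxide trans to the silyloxy group) | O=C1CC[C@H](O[Si](C)(C)C(C)(C)C)[C@H]2O[C@H]21 | intermediate
21 | 5-bromo-2,4-dichloropyridine | Clc1cc(Cl)c(Br)cn1 | starting material
22 | 5-bromo-2,4-bis[2-(trimethylsilyl)ethoxy]pyridine | C[Si](C)(C)CCOc1cc(OCC[Si](C)(C)C)c(Br)cn1 | intermediate
23 | {4,6-bis[2-(trimethylsilyl)ethoxy]pyridin-3-yl}lithium | [Li]c1cnc(OCC[Si](C)(C)C)cc1OCC[Si](C)(C)C | intermediate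
24 | (1R,2R,5S,6S)-2-{4,6-bis[2-(trimethylsilyl)ethoxy]pyridin-3-yl}-5-[(tert-butyldimethylsilyl)oxy]-7-oxabicyclo[4.1.0]heptan-2-ol | C[Si](C)(C)CCOc1cc(OCC[Si](C)(C)C)c(cn1)[C@]1(O)CC[C@H](O[Si](C)(C)C(C)(C)C)[C@H]2O[C@H]21 | intermediate
25 | C5-lithio lithium alkoxide of 24 (lithium on the ring carbon between the two alkoxy groups), stereocentres as in 24 | C[Si](C)(C)CCOc1ncc(c(OCC[Si](C)(C)C)c1[Li])[C@]1(O[Li])CC[C@H](O[Si](C)(C)C(C)(C)C)[C@H]2O[C@H]21 | intermediate
26 | (1R,2R,5S,6S)-2-{5-[[(1R,2R,4aS,6R,8aR)-2,6-dimethyl-1,2,4a,5,6,7,8,8a-octahydronaphthalen-1-yl](hydroxy)methyl]-4,6-bis[2-(trimethylsilyl)ethoxy]pyridin-3-yl}-5-[(tert-butyldimethylsilyl)oxy]-7-oxabicyclo[4.1.0]heptan-2-ol, both carbinol epimers | C[C@@H]1CC[C@H]2[C@H](C(O)c3c(OCC[Si](C)(C)C)c([C@]4(O)CC[C@H](O[Si](C)(C)C(C)(C)C)[C@H]5O[C@H]54)cnc3OCC[Si](C)(C)C)[C@H](C)C=C[C@@H]2C1 | intermediate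
27 | [(1R,2R,4aS,6R,8aR)-2,6-dimethyl-1,2,4a,5,6,7,8,8a-octahydronaphthalen-1-yl]{5-[(1R,2R,5S,6S)-5-[(tert-butyldimethylsilyl)oxy]-2-hydroxy-7-oxabicyclo[4.1.0]heptan-2-yl]-2,4-bis[2-(trimethylsilyl)ethoxy]pyridin-3-yl}methanone | C[C@@H]1CC[C@H]2[C@H](C(=O)c3c(OCC[Si](C)(C)C)c([C@]4(O)CC[C@H](O[Si](C)(C)C(C)(C)C)[C@H]5O[C@H]54)cnc3OCC[Si](C)(C)C)[C@H](C)C=C[C@@H]2C1 | intermediate
28 | 3-[(1R,2R,4aS,6R,8aR)-2,6-dimethyl-1,2,4a,5,6,7,8,8a-octahydronaphthalene-1-carbonyl]-5-[(1R,2R,5S,6R)-2,5-dihydroxy-7-oxabicyclo[4.1.0]heptan-2-yl]-4-hydroxypyridin-2(1H)-one | C[C@@H]1CC[C@H]2[C@H](C(=O)c3c(O)c([C@]4(O)CC[C@H](O)[C@H]5O[C@H]54)c[nH]c3=O)[C@H](C)C=C[C@@H]2C1 | intermediate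
29 | tetrakis(trimethylsilyl) derivative of 28 (2-silyloxypyridine form; 4-O, both cyclohexane oxygens silylated; stereocentres unchanged) | C[C@@H]1CC[C@H]2[C@H](C(=O)c3c(O[Si](C)(C)C)c([C@]4(O[Si](C)(C)C)CC[C@H](O[Si](C)(C)C)[C@H]5O[C@H]54)cnc3O[Si](C)(C)C)[C@H](C)C=C[C@@H]2C1 | intermediate
30 | pyridine N-oxide of 29 | C[C@@H]1CC[C@H]2[C@H](C(=O)c3c(O[Si](C)(C)C)c([C@]4(O[Si](C)(C)C)CC[C@H](O[Si](C)(C)C)[C@H]5O[C@H]54)c[n+]([O-])c3O[Si](C)(C)C)[C@H](C)C=C[C@@H]2C1 | intermediate
31 | 3-[(1R,2R,4aS,6R,8aR)-2,6-dimethyl-1,2,4a,5,6,7,8,8a-octahydronaphthalene-1-carbonyl]-5-[(1R,2R,5S,6R)-2,5-dihydroxy-7-oxabicyclo[4.1.0]heptan-2-yl]-1,4-dihydroxypyridin-2(1H)-one | C[C@@H]1CC[C@H]2[C@H](C(=O)c3c(O)c([C@]4(O)CC[C@H](O)[C@H]5O[C@H]54)cn(O)c3=O)[C@H](C)C=C[C@@H]2C1 | target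

Total step count: 19 (decalin aldehyde 9 steps, epoxy ketone 4 steps, pyridine 1 step, union and endgame 5 steps).
Longest linear sequence: 13 steps (steps 1–9, then 16–19).

Steps most likely to fail

Step 2. The titanium Lewis acid may ionise the acid-labile dimethyl ketal, leading to re-aromatisation. Face discrimination may also be insufficient with a diene as unreactive as isoprene, so that conversion or enantiomeric purity is low. The fallback replaces catalyst control by substrate control through a chiral, more robust ketal. Setting out from 2, acid-catalysed ketal exchange with enantiopure hydrobenzoin (BF3·OEt2, DME) would give the C2-symmetric dioxolane trans-7-methyl-2,3-diphenyl-1,4-dioxaspiro[4.5]deca-6,9-dien-8-one F1, in which a phenyl group covers one face of the unsubstituted alkene. A thermal or Et2AlCl-promoted Diels–Alder reaction with isoprene 3 would give the cis-fused hydrobenzoin-ketal adduct F2 as diastereomers that can be separated, so no enantiomeric excess is at stake. Methoxide epimerisation as in step 3 gives the trans-fused hydrobenzoin-ketal enone F3, and Wittig methylenation as in step 4 gives the methylidene hydrobenzoin ketal F4. Hydrolysis under somewhat stronger acid with in-situ hydrazone formation, as in step 5, releases the diol and comes back to the route at 8. The hydrobenzoin enantiomer is chosen so that the major adduct has the 4aR configuration.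

Step 6. Hydride may be delivered to the β face of the C=N bond, which would put the diazene on the α face and relay the wrong configuration to C2; the dienyl hydrazone may also isomerise towards an aromatic ring before it is reduced. The fallback inverts the relay with known chemistry. Setting out from 6, the hydrolysis half of step 5 is run alone and dienone 7 is isolated. Luche reduction (NaBH4, CeCl3·7H2O, MeOH, −78 °C) with the same β-face preference would give the α-alcohol (1R,4aR,8aR)-3,7-dimethyl-4-methylidene-1,4,4a,5,8,8a-hexahydronaphthalen-1-ol F5. Mitsunobu displacement with 2-nitrobenzenesulfonylhydrazide (PPh3, DEAD, THF, −30 °C → rt) then inverts this centre to the β-configured N-allyl-N-(2-nitrobenzenesulfonyl)hydrazine F6. This loses sulfinate on warming to give diazene 10, whose retro-ene fragmentation comes back to the route at 11.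

Step 19. N-oxidation of the electron-poor 3-acyl-2-silyloxypyridine may be incomplete, the molybdenum may be retained by the chelating hydroxamic acid and acylpyridone array, or oxidation may occur elsewhere, all at the last step on the most valuable material. The fallback makes the N–O bond before the alkene-bearing half is attached. Setting out from 24, mCPBA (CH2Cl2, rt) would give the pyridine N-oxide of 24 F7. NIS (MeCN) should iodinate the one free position activated by both alkoxy groups to give the 5-iodo N-oxide F8. Iodine–magnesium exchange with iPrMgCl·LiCl (2.1 equiv, THF, −40 °C), an exchange known to tolerate pyridine N-oxides, followed by addition to aldehyde 15 gives the carbinol N-oxide F9, and Dess–Martin oxidation gives the ketone N-oxide F10. The fluoride conditions of step 18 then cleave the 2-alkoxy N-oxide directly to the 1-hydroxy-2-pyridone and come back to the route at 31, bypassing 28.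

Further compounds
F1 | step 2 | trans-7-methyl-2,3-diphenyl-1,4-dioxaspiro[4.5]deca-6,9-dien-8-one (one enantiomer; configuration of the hydrobenzoin unit not encoded in the SMILES of F1–F4) | CC1=CC2(OC(c3ccccc3)C(c3ccccc3)O2)C=CC1=O
F2 | step 2 | cis-fused (4aR,8aS) isoprene adduct of F1 (hydrobenzoin ketal analogue of 4) | CC1=CC[C@@H]2C(=O)C(C)=CC3(OC(c4ccccc4)C(c4ccccc4)O3)[C@@H]2C1
F3 | step 2 | trans-fused (4aR,8aR) hydrobenzoin-ketal enone (analogue of 5) | CC1=CC[C@H]2C(=O)C(C)=CC3(OC(c4ccccc4)C(c4ccccc4)O3)[C@@H]2C1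
F4 | step 2 | methylidene hydrobenzoin ketal (analogue of 6) | CC1=CC[C@H]2C(=C)C(C)=CC3(OC(c4ccccc4)C(c4ccccc4)O3)[C@@H]2C1
F5 | step 6 | (1R,4aR,8aR)-3,7-dimethyl-4-methylidene-1,4,4a,5,8,8a-hexahydronaphthalen-1-ol | CC1=CC[C@H]2C(=C)C(C)=C[C@H](O)[C@@H]2C1
F6 | step 6 | N-[(1S,4aR,8aR)-3,7-dimethyl-4-methylidene-1,4,4a,5,8,8a-hexahydronaphthalen-1-yl]-N-(2-nitrobenzenesulfonyl)hydrazine | CC1=CC[C@H]2C(=C)C(C)=C[C@@H](N(N)S(=O)(=O)c3ccccc3[N+](=O)[O-])[C@@H]2C1
F7 | step 19 | pyridine N-oxide of 24 | C[Si](C)(C)CCOc1cc(OCC[Si](C)(C)C)c(c[n+]1[O-])[C@]1(O)CC[C@H](O[Si](C)(C)C(C)(C)C)[C@H]2O[C@H]21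
F8 | step 19 | 5-iodo derivative of F7 (iodine between the two alkoxy groups) | C[Si](C)(C)CCOc1c(I)c(OCC[Si](C)(C)C)c(c[n+]1[O-])[C@]1(O)CC[C@H](O[Si](C)(C)C(C)(C)C)[C@H]2O[C@H]21
F9 | step 19 | pyridine N-oxide of carbinol 26 | C[C@@H]1CC[C@H]2[C@H](C(O)c3c(OCC[Si](C)(C)C)c([C@]4(O)CC[C@H](O[Si](C)(C)C(C)(C)C)[C@H]5O[C@H]54)c[n+]([O-])c3OCC[Si](C)(C)C)[C@H](C)C=C[C@@H]2C1
F10 | step 19 | pyridine N-oxide of ketone 27 | C[C@@H]1CC[C@H]2[C@H](C(=O)c3c(OCC[Si](C)(C)C)c([C@]4(O)CC[C@H](O[Si](C)(C)C(C)(C)C)[C@H]5O[C@H]54)c[n+]([O-])c3OCC[Si](C)(C)C)[C@H](C)C=C[C@@H]2C1
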